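**One-step world.** In a one-step world, starting material and coupling partner give target, and the vessel changes only the time taken. This flask splits that step, lets starting material leak unaided to side product A, and lets target turn into its isomer.

all flasks: starting material 20 mM
- winter: coupling partner 12.0 mM; a single well-mixed tank run continuously and read at steady state, 2.5 d in it on average
- dusk: coupling partner 12.0 mM; a closed flask charged with all of it at once and left for 2.5 d; time 2.5 d
- spring: coupling partner 12.0 mM (fed, over 2.00 d); a stirred flask in which coupling partner is dosed at a steady rate over 2.00 d without added volume, worked up at 2.5 d; time 2.5 d
- summer: coupling partner 12.0 mM; a single well-mixed tank run continuously and read at steady state, 7.50 d in it on average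

    target ⇌ isomer of the product (K1 = 0.48, k1 = 1.2 × 10⁻⁴ /min)
    coupling partner + intermediate B → side product B (k2 = 0.016 /M/min)
    coupling partner + target ⇌ idle adduct, settled at all times (K3 = 150 /M)
    starting material + coupling partner → target (k4 = 0.047 /M/min)
    starting material → side product A (k5 = 1.6 × 10⁻⁴ /min)
    intermediate A → intermediate B (k6 = 1.1 × 10⁻⁴ /min)
    starting material + coupling partner → intermediate A (k7 = 0.035 /M/min)

- the set-up with the highest share of target in all that became target or side product A or side product B or isomer of the product, at the outlet or at the end ("none" if the first two lie within 2 percentage points) (winter / dusk / spring / summer / none)
- share of target in all that became target or side product A or side product B or isomer of the product, at the outlet or at the end, winter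
- share of target in all that became target or side product A or side product B or isomer of the product, at the outlet or at the end, dusk
- share of target in all that became target or side product A or side product B or isomer of the product, at the outlet or at the end, spring
- share of target in all that became target or side product A or side product B or isomer of the product, at the outlet or at the end, summer

- for target the idle adduct is counted in
- the stated concentrations are those of everything mixed, before any reaction; amounts are the same in each set-up
- the feed brings no volume worth counting
- run time (dusk): 2.5 d

**Which constants.** Side product B comes first. It lies behind intermediate A, whose half-life by its own step is 4.38 d, longer than the 2.5 d run, so an error in 0.016 /M/min moves the dusk flask little. Isomerisation needs care: the forward half-life of free target, 4.01 d, stands at 1.60 times the run, though at the charged coupling partner the idle adduct stands at 1.80 per free target. Coupling partner is the smaller charge, and 57.3 % of what couples with starting material makes target, so 0.035 /M/min counts. The pair 0.047 /M/min and 1.6 × 10⁻⁴ /min must be known well. Both rates carry starting material, which cancels, so their ratio compares free coupling partner with 3.40 mM: the even level, the free coupling partner at which target and side product A form equally fast. Free coupling partner over this level is the selectivity factor. At the level itself target takes half of the pair; with 1.6 × 10⁻⁴ /min doubled, a third.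

**Reckoned levels.** This reckoning neglects the adduct. The winter tank, taking the 8.00 mM of starting material that the charge of coupling partner leaves, is reckoned near 3.57 mM, so, counting target against side product A, the reckoned winter share lies under 51.2 %. The spring dose, reckoned at full starting material, balances coupling at 2.54 mM, below the even level; this is a level for the early dose, while starting material stands near its charge. The dusk flask opens at 3.52 times the even level and falls. So the reckoning, on that early level, sets spring under winter, puts summer, with its longer stay, low as well, and cannot part dusk from winter.

**Forecast and run.** The forecast names dusk, with 41.3 % for winter, 43.5 % for dusk, 39.5 % for spring and 29.8 % for summer, holding that “the idle adduct shields target from isomerisation”. The simulation gives dusk: winter 41.2 %, dusk 44.4 %, spring 35.6 %, summer 29.8 %.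

**Still moving.** The winter tank reads 3.19 mM of coupling partner, 0.938 times the even level. The spring flask peaks at 3.96 mM, 1.16 times that level. Neither the dusk flask nor the spring flask has come to rest. At ten times the time, 25.0 d, the dusk share stands at 28.1 %, down 16 percentage points. The spring share at 25.0 d stands at 24.5 %, down 11 points.

The numbers come from no measurement; the run is a simulation.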